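**Strategy.** The target is an alternating epicatechin tetramer, U1-(4β→6)-U2-(4α→8)-U3-(4β→6)-U4, with (2R,3R) units U1, U3 and (2S,3S) units U2, U4; it is cut at the three interflavan bonds. The pyran ring of U3 (O1, C2, C3, C4, C4a, C8a; likewise that of U1) is not closed directly. A cis-2-aryl-3-(hydroxymethyl)-2,3-dihydrobenzofuran, from an enantioselective rhodium-carbenoid C–H insertion, is ring-expanded: the trioxygenated ring A bridges C3 and the exocyclic CH2 as a phenonium ion, aryl carbon C4a moves to that CH2 (the future C4), and water enters C3 with inversion, giving the 2,3-cis alcohol. Bromine-capped, orthogonally activated C4 cations then join the units.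

Key step: step 6

Remarks: (+)-epicatechin, 3,5-bis(benzyloxy)phenol and 3,4-bis(benzyloxy)benzyl chloride are taken as purchasable. Whichever enantiomer of Rh2(PTTL)4 delivers the (2S,3R) sense of induction is used. Flavan numbering is used for flavan-type compounds, benzofuran numbering for 8–10.

Step 1
Reactants: 1 3,5-bis(benzyloxy)phenol
Product: 2 4,6-bis(benzyloxy)-1-benzofuran-2,3-dione
Conditions: (COCl)2, Et2O, 0 °C to reflux
Reagents that add atoms: oxalyl chloride, O=C(Cl)C(=O)Cl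
Why: O-acylation of the phenol followed by intramolecular Friedel–Crafts acylation at either of the two equivalent ortho positions gives the coumarandione, as known for 3,5-dialkoxyphenols.

Step 2
Reactants: 2 4,6-bis(benzyloxy)-1-benzofuran-2,3-dione; 3 3,4-bis(benzyloxy)benzyl chloride
Product: 5 methyl {2,4-bis(benzyloxy)-6-[(3,4-bis(benzyloxy)benzyl)oxy]phenyl}(oxo)acetate, via hydroxy keto ester 4 (not isolated)
Conditions: K2CO3, MeOH, 0 °C to rt; evaporate; then 3, K2CO3, KI (cat.), DMF, 50 °C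
Reagents that add atoms: methanol, CO
Why: Methoxide opens the lactone carbonyl to the aryl glyoxylate phenoxide, which is O-alkylated by the benzylic chloride (Williamson ether synthesis); no stereocentre is formed.

Step 3
Reactants: 5 methyl {2,4-bis(benzyloxy)-6-[(3,4-bis(benzyloxy)benzyl)oxy]phenyl}(oxo)acetate
Product: 7 methyl {2,4-bis(benzyloxy)-6-[(3,4-bis(benzyloxy)benzyl)oxy]phenyl}(diazo)acetate, via tosylhydrazone 6 (not isolated)
Conditions: TsNHNH2, TsOH (cat.), toluene, 80 °C; then DBU, CH2Cl2, 0 °C to rt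
Reagents that add atoms: p-toluenesulfonyl hydrazide, Cc1ccc(S(=O)(=O)NN)cc1
Why: Condensation to the tosylhydrazone and base-induced loss of sulfinate (Bamford–Stevens route to aryldiazoacetates) should give the donor/acceptor diazo ester.

Step 4
Reactants: 7 methyl {2,4-bis(benzyloxy)-6-[(3,4-bis(benzyloxy)benzyl)oxy]phenyl}(diazo)acetate
Product: 8 methyl (2S,3R)-4,6-bis(benzyloxy)-2-[3,4-bis(benzyloxy)phenyl]-2,3-dihydro-1-benzofuran-3-carboxylate (2,3-cis)
Conditions: dirhodium tetrakis[N-phthaloyl-tert-leucinate], Rh2(PTTL)4 (1 mol%, enantiomer giving the (2S,3R) ester), toluene, −60 °C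
Reagents that add atoms: none
Why: Intramolecular 1,5 C–H insertion of the rhodium carbenoid into the benzylic ether C–H closes the dihydrobenzofuran; the concerted insertion gives the kinetic 2,3-cis ester, the chiral carboxylate ligands choose the enantiotopic hydrogen and so set C2 and C3, and the more hydridic 3,4-dialkoxybenzylic C–H should react in preference to the plain benzyl ether at the other ortho position.

Step 5
Reactants: 8 methyl (2S,3R)-cis-dihydrobenzofuran-3-carboxylate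
Product: 9 [(2S,3S)-4,6-bis(benzyloxy)-2-[3,4-bis(benzyloxy)phenyl]-2,3-dihydro-1-benzofuran-3-yl]methanol (2,3-cis)
Conditions: i-Bu2AlH, CH2Cl2, −78 to −20 °C
Reagents that add atoms: none
Why: Non-basic hydride reduction of the ester at low temperature should leave the epimerisable cis C3 centre untouched.

Step 6
Reactants: 9 [(2S,3S)-4,6-bis(benzyloxy)-2-[3,4-bis(benzyloxy)phenyl]-2,3-dihydro-1-benzofuran-3-yl]methanol
Product: 11 5,7,3',4'-tetra-O-benzyl-(−)-epicatechin, (2R,3R)-5,7-bis(benzyloxy)-2-[3,4-bis(benzyloxy)phenyl]chroman-3-ol, via primary mesylate 10 (not isolated)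
Conditions: MsCl, Et3N, CH2Cl2, −40 °C; then (CF3)2CHOH–H2O (9:1), 2,6-lutidine, 0 °C to rt
Reagents that add atoms: water, O (the mesyl group of intermediate 10 comes from methanesulfonyl chloride, CS(=O)(=O)Cl, and is lost again)
Why: Proposed new method: ionisation of the primary mesylate in the strongly ionising, weakly nucleophilic medium is assisted by the ipso carbon C3a of the 2,4,6-trioxygenated ring A, giving a spiro-cyclopropyl arenium (phenonium) ion that bridges C3 and the exocyclic CH2; water then opens the bridge at C3, so that the aryl carbon has moved from C3 to CH2 and the five-membered O1–C2–C3–C3a–C7a ring has become the six-membered O1–C2–C3–C4–C4a–C8a ring. The closest known reactions are the neophyl-type Wagner–Meerwein 1,2-aryl shifts in solvolyses of 2-aryl-1-propyl and neophyl sulfonates and the Demjanov ring expansion. The six-membered ring is not closed directly: a 3-exo attack of the arene π-system on CH2 forms the bridge, and cleavage of the C3–C3a bond expands the ring. The new C3 stereocentre is controlled by the bridge, because water must enter anti to the departing aryl carbon, which in the cis precursor places the hydroxyl cis to the C2 aryl group (2R,3R), while C2 is untouched. The step needs opening at C3 and not at CH2, which should be favoured because C3 is the more substituted terminus and its bond to C3a is the strained fusion bond of the bicyclo[3.1.0] unit (opening at CH2 only returns 9, which is recycled). It also needs no hydride or aryl shift from C2, which is secured because neither H-2 nor the C2 aryl group is antiperiplanar to the C3–C3a bond in the five-membered ring, and the lutidine buffer protects the acid-labile O1–C2 benzylic ether.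

Step 7
Reactants: 11 5,7,3',4'-tetra-O-benzyl-(−)-epicatechin
Product: 12 5,7,3',4'-tetra-O-benzyl-4β-(2-ethoxyethoxy)-(−)-epicatechin (2,3-cis, 3,4-trans)
Conditions: DDQ, EtOCH2CH2OH, CH2Cl2, rt
Reagents that add atoms: 2-ethoxyethanol, CCOCCO
Why: DDQ abstracts hydride from the benzylic C4 position activated by ring A and the alcohol traps the cation anti to the C3 hydroxyl, the known oxidative C4 alkoxylation of benzylated epicatechin.

Step 8
Reactants: 12 5,7,3',4'-tetra-O-benzyl-4β-(2-ethoxyethoxy)-(−)-epicatechin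
Product: 13 6,8-dibromo-5,7,3',4'-tetra-O-benzyl-4β-(2-ethoxyethoxy)-(−)-epicatechin
Conditions: NBS (2.1 equiv), NaHCO3, CH2Cl2, −20 °C to rt
Reagents that add atoms: N-bromosuccinimide, O=C1CCC(=O)N1Br
Why: Electrophilic aromatic bromination fills both free ring A positions (C8, then C6), so that this unit can later act only as an electrophile.

Step 9
Reactants: 14 (+)-epicatechin, (2S,3S)
Product: 15 5,7,3',4'-tetra-O-benzyl-(+)-epicatechin
Conditions: BnBr, K2CO3, DMF, 0 °C to rt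
Reagents that add atoms: benzyl bromide, BrCc1ccccc1
Why: Williamson benzylation of the four phenols, which are far more acidic than the C3 alcohol.

Step 10
Reactants: 15 5,7,3',4'-tetra-O-benzyl-(+)-epicatechin
Product: 16 8-bromo-5,7,3',4'-tetra-O-benzyl-(+)-epicatechin
Conditions: NBS (1.0 equiv), CH2Cl2, −78 °C
Reagents that add atoms: N-bromosuccinimide, O=C1CCC(=O)N1Br
Why: The known C8-selective bromination of benzylated epicatechin blocks C8, so that later Friedel–Crafts reactions of this unit can only occur at C6.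

Step 11
Reactants: 16 8-bromo-5,7,3',4'-tetra-O-benzyl-(+)-epicatechin
Product: 17 8-bromo-5,7,3',4'-tetra-O-benzyl-4α-(2-ethoxyethoxy)-(+)-epicatechin (2,3-cis, 3,4-trans)
Conditions: DDQ, EtOCH2CH2OH, CH2Cl2, rt
Reagents that add atoms: 2-ethoxyethanol, CCOCCO
Why: The same DDQ-mediated benzylic C4 alkoxylation as in step 7, in the mirror-image series; the alcohol adds anti to the C3 hydroxyl.

Step 12
Reactants: 17 8-bromo-5,7,3',4'-tetra-O-benzyl-4α-(2-ethoxyethoxy)-(+)-epicatechin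
Product: 18 8-bromo-5,7,3',4'-tetra-O-benzyl-4α-[(2,6-dimethylphenyl)sulfanyl]-(+)-epicatechin (3,4-trans)
Conditions: 2,6-Me2C6H3SH, BF3·OEt2, CH2Cl2, −78 to −40 °C
Reagents that add atoms: 2,6-dimethylbenzenethiol, Cc1cccc(C)c1S
Why: The Lewis acid ionises the C4 ether and the thiol traps the cation anti to the C3 hydroxyl (SN1 exchange), giving a 3,4-trans thioether that is inert to hard Lewis acids.

Step 13
Reactants: 13 6,8-dibromo-tetra-O-benzyl-4β-(2-ethoxyethoxy)-(−)-epicatechin; 18 8-bromo-tetra-O-benzyl-4α-[(2,6-dimethylphenyl)sulfanyl]-(+)-epicatechin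
Product: 19 dimer U1–U2: 6,8-dibromo-tetra-O-benzyl-(−)-epicatechin-(4β→6)-[8-bromo-tetra-O-benzyl-4α-(2,6-dimethylphenylsulfanyl)-(+)-epicatechin]
Conditions: BF3·OEt2, 4 Å MS, CH2Cl2, −78 to −30 °C (18 in excess)
Reagents that add atoms: none
Why: Friedel–Crafts-type flavan C4 arylation: BF3 ionises only the C4 ether of 13, and the cation is attacked by the only free ring A position (C6) of 18, anti to the C3 hydroxyl, which sets the 4β centre of U1.

Step 14
Reactants: 19 dimer U1–U2 with the C4 thioether on U2; 12 5,7,3',4'-tetra-O-benzyl-4β-(2-ethoxyethoxy)-(−)-epicatechin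
Product: 20 trimer U1–U2–U3: 6,8-dibromo-tetra-O-benzyl-(−)-epicatechin-(4β→6)-[8-bromo-tetra-O-benzyl-(+)-epicatechin]-(4α→8)-[tetra-O-benzyl-4β-(2-ethoxyethoxy)-(−)-epicatechin]
Conditions: AgBF4, 2,6-di-tert-butyl-4-methylpyridine, 4 Å MS, THF, −40 to 0 °C (12 in excess)
Reagents that add atoms: none
Why: Thiophilic activation of the C4 thioether by Ag+ (the C4 ether of 12 is kept intact by the hindered base) gives the C4 cation of U2, which is attacked by the more nucleophilic C8 of 12 anti to the C3 hydroxyl, setting the 3,4-trans (4α) centre.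

Step 15
Reactants: 20 trimer U1–U2–U3
Product: 21 trimer U1–U2–U3 carrying an additional bromine at C6 of U3
Conditions: NBS (1.05 equiv), CH2Cl2, −40 to 0 °C
Reagents that add atoms: N-bromosuccinimide, O=C1CCC(=O)N1Br
Why: Electrophilic bromination at the only ring A position that is neither substituted nor on a bromine-deactivated ring caps C6 of U3 and so prevents self-condensation in the last coupling.

Step 16
Reactants: 21 bromine-capped trimer U1–U2–U3; 16 8-bromo-5,7,3',4'-tetra-O-benzyl-(+)-epicatechin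
Product: 22 protected tetramer: hexadeca-O-benzyl-pentabromo U1-(4β→6)-U2-(4α→8)-U3-(4β→6)-U4 (Br at C6 and C8 of U1, C8 of U2, C6 of U3, C8 of U4)
Conditions: BF3·OEt2, 4 Å MS, CH2Cl2, −78 to −20 °C (16 in excess)
Reagents that add atoms: none
Why: BF3 ionises the C4 ether of U3, and the cation is attacked by C6 of 16 (C8 is blocked) anti to the C3 hydroxyl, setting the 4β centre of U3 in a halogen-capped Friedel–Crafts flavan coupling.

Step 17
Reactants: 22 protected tetramer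
Product: 23 CNP0120618.2
Conditions: H2 (1 atm), Pd(OH)2/C, Et3N, THF–MeOH–H2O, rt
Reagents that add atoms: none
Why: Hydrogenolysis should cleave the sixteen benzyl ethers and the five aryl C–Br bonds without touching any stereocentre, while Et3N takes up HBr to protect the acid-labile interflavan bonds.

**Compound list**

1 | 3,5-bis(benzyloxy)phenol | Oc1cc(OCc2ccccc2)cc(OCc2ccccc2)c1 | starting material
2 | 4,6-bis(benzyloxy)-1-benzofuran-2,3-dione | O=C1Oc2cc(OCc3ccccc3)cc(OCc3ccccc3)c2C1=O | intermediate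
3 | 3,4-bis(benzyloxy)benzyl chloride | ClCc1ccc(OCc2ccccc2)c(OCc2ccccc2)c1 | starting material
4 | methyl [2,4-bis(benzyloxy)-6-hydroxyphenyl](oxo)acetate (not isolated) | COC(=O)C(=O)c1c(O)cc(OCc2ccccc2)cc1OCc1ccccc1 | intermediate
5 | methyl {2,4-bis(benzyloxy)-6-[(3,4-bis(benzyloxy)benzyl)oxy]phenyl}(oxo)acetate | COC(=O)C(=O)c1c(OCc2ccc(OCc3ccccc3)c(OCc3ccccc3)c2)cc(OCc2ccccc2)cc1OCc1ccccc1 | intermediate
6 | tosylhydrazone of 5 (not isolated) | COC(=O)C(=NNS(=O)(=O)c1ccc(C)cc1)c1c(OCc2ccc(OCc3ccccc3)c(OCc3ccccc3)c2)cc(OCc2ccccc2)cc1OCc1ccccc1 | intermediate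
7 | methyl {2,4-bis(benzyloxy)-6-[(3,4-bis(benzyloxy)benzyl)oxy]phenyl}(diazo)acetate | COC(=O)C(=[N+]=[N-])c1c(OCc2ccc(OCc3ccccc3)c(OCc3ccccc3)c2)cc(OCc2ccccc2)cc1OCc1ccccc1 | intermediate
8 | methyl (2S,3R)-4,6-bis(benzyloxy)-2-[3,4-bis(benzyloxy)phenyl]-2,3-dihydro-1-benzofuran-3-carboxylate (cis) | O1[C@H](c4ccc(OCc9ccccc9)c(OCc9ccccc9)c4)[C@H](C(=O)OC)c2c(OCc9ccccc9)cc(OCc9ccccc9)cc21 | intermediate
9 | [(2S,3S)-4,6-bis(benzyloxy)-2-[3,4-bis(benzyloxy)phenyl]-2,3-dihydro-1-benzofuran-3-yl]methanol (cis) | O1[C@H](c4ccc(OCc9ccccc9)c(OCc9ccccc9)c4)[C@H](CO)c2c(OCc9ccccc9)cc(OCc9ccccc9)cc21 | intermediate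
10 | methanesulfonate of 9, (2S,3S) (not isolated) | O1[C@H](c4ccc(OCc9ccccc9)c(OCc9ccccc9)c4)[C@H](COS(C)(=O)=O)c2c(OCc9ccccc9)cc(OCc9ccccc9)cc21 | intermediate
11 | 5,7,3',4'-tetra-O-benzyl-(−)-epicatechin, (2R,3R) | C(Oc1cc(OCc9ccccc9)c2c(c1)O[C@H](c4ccc(OCc9ccccc9)c(OCc9ccccc9)c4)[C@H](O)C2)c9ccccc9 | intermediate
12 | 5,7,3',4'-tetra-O-benzyl-4β-(2-ethoxyethoxy)-(−)-epicatechin (3,4-trans) | C(Oc1cc(OCc9ccccc9)c2c(c1)O[C@H](c4ccc(OCc9ccccc9)c(OCc9ccccc9)c4)[C@H](O)[C@H]2OCCOCC)c9ccccc9 | intermediate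
13 | 6,8-dibromo-5,7,3',4'-tetra-O-benzyl-4β-(2-ethoxyethoxy)-(−)-epicatechin | C(Oc1c(Br)c(OCc9ccccc9)c2c(c1Br)O[C@H](c4ccc(OCc9ccccc9)c(OCc9ccccc9)c4)[C@H](O)[C@H]2OCCOCC)c9ccccc9 | intermediate
14 | (+)-epicatechin, (2S,3S) | Oc1cc(O)c2c(c1)O[C@@H](c1ccc(O)c(O)c1)[C@@H](O)C2 | starting material
15 | 5,7,3',4'-tetra-O-benzyl-(+)-epicatechin | C(Oc1cc(OCc9ccccc9)c2c(c1)O[C@@H](c4ccc(OCc9ccccc9)c(OCc9ccccc9)c4)[C@@H](O)C2)c9ccccc9 | intermediate
16 | 8-bromo-5,7,3',4'-tetra-O-benzyl-(+)-epicatechin | C(Oc1cc(OCc9ccccc9)c2c(c1Br)O[C@@H](c4ccc(OCc9ccccc9)c(OCc9ccccc9)c4)[C@@H](O)C2)c9ccccc9 | intermediate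
17 | 8-bromo-5,7,3',4'-tetra-O-benzyl-4α-(2-ethoxyethoxy)-(+)-epicatechin (3,4-trans) | C(Oc1cc(OCc9ccccc9)c2c(c1Br)O[C@@H](c4ccc(OCc9ccccc9)c(OCc9ccccc9)c4)[C@@H](O)[C@@H]2OCCOCC)c9ccccc9 | intermediate
18 | 8-bromo-5,7,3',4'-tetra-O-benzyl-4α-[(2,6-dimethylphenyl)sulfanyl]-(+)-epicatechin (3,4-trans) | C(Oc1cc(OCc9ccccc9)c2c(c1Br)O[C@@H](c4ccc(OCc9ccccc9)c(OCc9ccccc9)c4)[C@@H](O)[C@@H]2Sc5c(C)cccc5C)c9ccccc9 | intermediate
19 | dimer U1–U2 (Br at C6, C8 of U1 and C8 of U2; thioether at C4 of U2) | C(c9ccccc9)Oc1c(Br)c(OCc9ccccc9)c2c(c1Br)O[C@H](c4ccc(OCc9ccccc9)c(OCc9ccccc9)c4)[C@H](O)[C@H]2c1c(OCc9ccccc9)c(Br)c2c(c1OCc9ccccc9)[C@@H](Sc5c(C)cccc5C)[C@H](O)[C@H](c4ccc(OCc9ccccc9)c(OCc9ccccc9)c4)O2 | intermediate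
20 | trimer U1–U2–U3 (4β-(2-ethoxyethoxy) on U3) | C(c9ccccc9)Oc1c(Br)c(OCc9ccccc9)c2c(c1Br)O[C@H](c4ccc(OCc9ccccc9)c(OCc9ccccc9)c4)[C@H](O)[C@H]2c1c(OCc9ccccc9)c(Br)c2c(c1OCc9ccccc9)[C@@H](c1c(OCc9ccccc9)cc(OCc9ccccc9)c3c1O[C@H](c4ccc(OCc9ccccc9)c(OCc9ccccc9)c4)[C@H](O)[C@H]3OCCOCC)[C@H](O)[C@H](c4ccc(OCc9ccccc9)c(OCc9ccccc9)c4)O2 | intermediate
21 | trimer U1–U2–U3 with Br at C6 of U3 | C(c9ccccc9)Oc1c(Br)c(OCc9ccccc9)c2c(c1Br)O[C@H](c4ccc(OCc9ccccc9)c(OCc9ccccc9)c4)[C@H](O)[C@H]2c1c(OCc9ccccc9)c(Br)c2c(c1OCc9ccccc9)[C@@H](c1c(OCc9ccccc9)c(Br)c(OCc9ccccc9)c3c1O[C@H](c4ccc(OCc9ccccc9)c(OCc9ccccc9)c4)[C@H](O)[C@H]3OCCOCC)[C@H](O)[C@H](c4ccc(OCc9ccccc9)c(OCc9ccccc9)c4)O2 | intermediate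
22 | protected tetramer (sixteen benzyl ethers, five bromines) | C(c9ccccc9)Oc1c(Br)c(OCc9ccccc9)c2c(c1Br)O[C@H](c4ccc(OCc9ccccc9)c(OCc9ccccc9)c4)[C@H](O)[C@H]2c1c(OCc9ccccc9)c(Br)c2c(c1OCc9ccccc9)[C@@H](c1c(OCc9ccccc9)c(Br)c(OCc9ccccc9)c3c1O[C@H](c4ccc(OCc9ccccc9)c(OCc9ccccc9)c4)[C@H](O)[C@H]3c1c(OCc9ccccc9)c(Br)c3c(c1OCc9ccccc9)C[C@H](O)[C@H](c4ccc(OCc9ccccc9)c(OCc9ccccc9)c4)O3)[C@H](O)[C@H](c4ccc(OCc9ccccc9)c(OCc9ccccc9)c4)O2 | intermediate
23 | CNP0120618.2 | Oc1cc(O)c2c(c1)O[C@H](c1ccc(O)c(O)c1)[C@H](O)[C@H]2c1c(O)cc2c(c1O)[C@@H](c1c(O)cc(O)c3c1O[C@H](c1ccc(O)c(O)c1)[C@H](O)[C@H]3c1c(O)cc3c(c1O)C[C@H](O)[C@H](c1ccc(O)c(O)c1)O3)[C@H](O)[C@H](c1ccc(O)c(O)c1)O2 | target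

**Step count.** Total: 17 steps. Longest linear sequence: 13 steps (steps 1–8, then 13–17).

**Steps most likely to fail**

1. Step 6 (Proposed new method). The bridged ion may be opened by water at the exocyclic CH2, which only returns 9. It may also lose a proton to a flavene, or the O1–C2 benzylic ether may ionise. Fallback (known chemistry, ring expansion by diazotisation instead of sulfonate solvolysis): from 9, Mitsunobu azidation (diphenylphosphoryl azide, PPh3, diisopropyl azodicarboxylate, THF) should give the primary azide F1. Staudinger reduction (PPh3, THF–H2O) should give the primary amine F2. Diazotisation (NaNO2, aqueous AcOH, 0 °C) then triggers the Demjanov ring expansion, in which the same aryl carbon migrates as N2 leaves and water adds to C3. The route is rejoined at 11.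

2. Step 14. The C4 ether of the nucleophile 12 may be ionised by acid formed during the silver-mediated coupling, which would lead to self-condensation instead of the cross-coupling. Fallback (no C4 leaving group on the nucleophile; the lower half is built first): from 12, iodination at C8 (N-iodosuccinimide, CH2Cl2, −78 °C) should give the 8-iodo ether F3. BF3·OEt2-mediated coupling of F3 with excess 16 should give the U3–U4 dimer F4, with iodine at C8 of U3. Iodine–magnesium exchange selective over the aryl bromide (i-PrMgCl·LiCl, THF, −20 °C, then MeOH) should give the deiodinated dimer F5. AgBF4-mediated coupling of 19 with F5 at the free C8 of U3 should give the tetrabromo protected tetramer F6. Hydrogenolysis as in step 17 rejoins the route at 23.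

3. Step 4. Facial control by the chiral catalyst may be poor on this doubly ortho-substituted aryl diazoacetate, and insertion into the neighbouring benzyl ether may compete. Fallback (racemic insertion, then enzymatic resolution): from 7, Rh2(OAc)4 in CH2Cl2 should give ester 8 together with its enantiomer F7. Reduction with i-Bu2AlH should give alcohol 9 together with its enantiomer F8. Lipase-catalysed acetylation (Burkholderia cepacia lipase, vinyl acetate, tert-butyl methyl ether) is assumed to acylate the (2R,3R)-alcohol to the acetate F9. Unreacted (2S,3S)-9 is separated, and the route is rejoined at 9.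

**Further compounds**

F1 | step 6 | (2S,3S)-3-(azidomethyl)-4,6-bis(benzyloxy)-2-[3,4-bis(benzyloxy)phenyl]-2,3-dihydro-1-benzofuran (cis) | O1[C@H](c4ccc(OCc9ccccc9)c(OCc9ccccc9)c4)[C@H](CN=[N+]=[N-])c2c(OCc9ccccc9)cc(OCc9ccccc9)cc21
F2 | step 6 | [(2S,3S)-4,6-bis(benzyloxy)-2-[3,4-bis(benzyloxy)phenyl]-2,3-dihydro-1-benzofuran-3-yl]methanamine (cis) | O1[C@H](c4ccc(OCc9ccccc9)c(OCc9ccccc9)c4)[C@H](CN)c2c(OCc9ccccc9)cc(OCc9ccccc9)cc21
F3 | step 14 | 8-iodo-5,7,3',4'-tetra-O-benzyl-4β-(2-ethoxyethoxy)-(−)-epicatechin | C(Oc1cc(OCc9ccccc9)c2c(c1I)O[C@H](c4ccc(OCc9ccccc9)c(OCc9ccccc9)c4)[C@H](O)[C@H]2OCCOCC)c9ccccc9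
F4 | step 14 | dimer U3–U4: 8-iodo-tetra-O-benzyl-(−)-epicatechin-(4β→6)-[8-bromo-tetra-O-benzyl-(+)-epicatechin] | C(Oc1cc(OCc9ccccc9)c2c(c1I)O[C@H](c4ccc(OCc9ccccc9)c(OCc9ccccc9)c4)[C@H](O)[C@H]2c1c(OCc9ccccc9)c(Br)c3c(c1OCc9ccccc9)C[C@H](O)[C@H](c4ccc(OCc9ccccc9)c(OCc9ccccc9)c4)O3)c9ccccc9
F5 | step 14 | dimer U3–U4: tetra-O-benzyl-(−)-epicatechin-(4β→6)-[8-bromo-tetra-O-benzyl-(+)-epicatechin] | C(Oc1cc(OCc9ccccc9)c2c(c1)O[C@H](c4ccc(OCc9ccccc9)c(OCc9ccccc9)c4)[C@H](O)[C@H]2c1c(OCc9ccccc9)c(Br)c3c(c1OCc9ccccc9)C[C@H](O)[C@H](c4ccc(OCc9ccccc9)c(OCc9ccccc9)c4)O3)c9ccccc9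
F6 | step 14 | protected tetramer with four bromines (C6 and C8 of U1, C8 of U2, C8 of U4) | C(c9ccccc9)Oc1c(Br)c(OCc9ccccc9)c2c(c1Br)O[C@H](c4ccc(OCc9ccccc9)c(OCc9ccccc9)c4)[C@H](O)[C@H]2c1c(OCc9ccccc9)c(Br)c2c(c1OCc9ccccc9)[C@@H](c1c(OCc9ccccc9)cc(OCc9ccccc9)c3c1O[C@H](c4ccc(OCc9ccccc9)c(OCc9ccccc9)c4)[C@H](O)[C@H]3c1c(OCc9ccccc9)c(Br)c3c(c1OCc9ccccc9)C[C@H](O)[C@H](c4ccc(OCc9ccccc9)c(OCc9ccccc9)c4)O3)[C@H](O)[C@H](c4ccc(OCc9ccccc9)c(OCc9ccccc9)c4)O2
F7 | step 4 | methyl (2R,3S)-4,6-bis(benzyloxy)-2-[3,4-bis(benzyloxy)phenyl]-2,3-dihydro-1-benzofuran-3-carboxylate (cis, enantiomer of 8) | O1[C@@H](c4ccc(OCc9ccccc9)c(OCc9ccccc9)c4)[C@@H](C(=O)OC)c2c(OCc9ccccc9)cc(OCc9ccccc9)cc21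
F8 | step 4 | [(2R,3R)-4,6-bis(benzyloxy)-2-[3,4-bis(benzyloxy)phenyl]-2,3-dihydro-1-benzofuran-3-yl]methanol (cis, enantiomer of 9) | O1[C@@H](c4ccc(OCc9ccccc9)c(OCc9ccccc9)c4)[C@@H](CO)c2c(OCc9ccccc9)cc(OCc9ccccc9)cc21
F9 | step 4 | [(2R,3R)-4,6-bis(benzyloxy)-2-[3,4-bis(benzyloxy)phenyl]-2,3-dihydro-1-benzofuran-3-yl]methyl acetate | O1[C@@H](c4ccc(OCc9ccccc9)c(OCc9ccccc9)c4)[C@@H](COC(C)=O)c2c(OCc9ccccc9)cc(OCc9ccccc9)cc21
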